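**Retrosynthetic overview**
Feature: the furan ring O1–C2=C3–C3a–C7a carries resorcinol ring B on C2 and CHO on C3. Its five ring atoms are O1, C2, C4, C4a and C8a of a 2-arylchromenylium (flavylium) ring C, and the formyl carbon is that ring's C3 moved outside, so the C15 core is one flavylium salt.
Disconnection 1: the prenyl groups at C7 (ring A) and C5' (ring B) go back to aryl bromides (twofold Stille coupling), because an ortho-prenylphenol would not survive strong acid.
Disconnection 2: the benzofuran C2–C3 bond goes back, through a peroxide-induced Baeyer–Villiger-type ring contraction, to the 8,5'-dibromo-7,2',4'-trihydroxyflavylium chloride.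
Disconnection 3: the flavylium C3–C4 and O1–C2 bonds go back to 3-bromo-2,4-dihydroxybenzaldehyde (from 2-bromoresorcinol) and 5-bromo-2,4-dihydroxyacetophenone.
Ring order: benzene rings A and B are bought, the six-membered pyrylium ring C is closed in step 3, and it is contracted to the five-membered furan in step 4.

Key step: step 4

Remark: the target has no stereocentre and no stereodefined double bond, so stereocentres that arise in transient intermediates are left unassigned.

**Step 1**
Reactants: 1 resacetophenone (2,4-dihydroxyacetophenone)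
Product: 2 bromoketone 1-(5-bromo-2,4-dihydroxyphenyl)ethan-1-one
Conditions: NBS (1.0 equiv), MeCN, 0 → 20 °C
Reagents that add atoms: N-bromosuccinimide, O=C1CCC(=O)N1Br
Why: Electrophilic aromatic bromination: C5 is ortho to the 4-OH and para to the 2-OH and is less crowded than C3 between the two hydroxyls, so one equivalent of reagent at low temperature should stop at the 5-bromide.

**Step 2**
Reactants: 3 bromoresorcinol (2-bromobenzene-1,3-diol)
Product: 5 aldehyde 3-bromo-2,4-dihydroxybenzaldehyde, via aryl iminium chloride 4 (not isolated)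
Conditions: POCl3, DMF, MeCN, −10 → 25 °C; then H2O, 50 °C
Reagents that add atoms: N,N-dimethylformamide, CN(C)C=O; water, O
Why: Vilsmeier–Haack formylation: C4 and C6 of 3 are equivalent and are the only positions ortho/para to both hydroxyls, so the chloroiminium ion can give only one ring-substituted iminium salt, which water hydrolyses to the aldehyde.

**Step 3**
Reactants: 2 bromoketone 1-(5-bromo-2,4-dihydroxyphenyl)ethan-1-one; 5 aldehyde 3-bromo-2,4-dihydroxybenzaldehyde
Product: 7 flavylium salt 8-bromo-2-(5-bromo-2,4-dihydroxyphenyl)-7-hydroxychromenylium chloride, via 2-hydroxychalcone 6 (not isolated)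
Conditions: HCl (g), AcOH, 10 → 20 °C; Et2O (precipitation)
Reagents that add atoms: hydrogen chloride, Cl
Why: Acid-catalysed Claisen–Schmidt aldol condensation followed by cyclodehydration (the classical flavylium salt synthesis): the enol of 2 adds to protonated 5, chalcone 6 rotates about its protonated enone, its ortho-hydroxyl attacks the ketone carbon (6-exo-trig) and loss of water gives the aromatic pyrylium salt, whose precipitation pulls the equilibria forward, while the aryl bromides should hold because chloride is a poor acceptor for electrophilic bromine.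

**Step 4**
Reactants: 7 flavylium salt 8-bromo-2-(5-bromo-2,4-dihydroxyphenyl)-7-hydroxychromenylium chloride
Product: 11 dibromo formylbenzofuran 7-bromo-2-(5-bromo-2,4-dihydroxyphenyl)-6-hydroxy-1-benzofuran-3-carbaldehyde, via C2 hydroperoxide 8 (not isolated), via aryl ester aldehyde 9 (not isolated), via cyclic hemiketal 10 (not isolated)
Conditions: 30% aq H2O2 (3 equiv), NaOAc (1.5 equiv), MeOH–H2O, pH 4–5, 0 → 20 °C
Reagents that add atoms: hydrogen peroxide, OO
Why: H2O2, an alpha-effect nucleophile, adds to C2 of the cation to give hydroperoxide 8, whose O–O bond breaks while C3 shifts from C2 to oxygen (Criegee or Baeyer–Villiger type 1,2-shift), and water opens the resulting seven-membered dioxacarbenium ion to the aryl ester aldehyde 9. The enol of 9 then bonds through its benzylic carbon (former C4) to the aroyl carbonyl carbon (former C2) to give hemiketal 10, and loss of water leaves the aromatic furan with former C3 as the formyl group. The closest known reaction is the hydrogen peroxide oxidation of 3-unsubstituted flavylium salts to 2-aryl-3-formylbenzofurans, and of 2',4',7-trihydroxy-3-methoxyflavylium salts to the matching benzofuran-3-carboxylic esters, in weakly acidic aqueous methanol. The furan closes in the 5-(enol-exo)-exo-trig mode and no stereocentre survives, since C2 of 8 and C2/C3 of 10 become sp2 again. Two selectivities are needed: attack at C2 and not C4, secured because C2 next to O1 carries the most charge, C4 adducts revert in the buffer and only the C2 adduct has an irreversible exit; and migration of C3 and not of ring B, secured because C3 is the electron-rich beta carbon of a 4-hydroxystyrene (7-OH para to C4a) and its shift leaves a cation held by two oxygens and ring B. The acetate buffer takes up the HCl that is released, which keeps 9 from hydrolysing before ring closure and holds back chloride oxidation and Dakin cleavage of the product aldehyde.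

**Step 5**
Reactants: 11 dibromo formylbenzofuran 7-bromo-2-(5-bromo-2,4-dihydroxyphenyl)-6-hydroxy-1-benzofuran-3-carbaldehyde
Product: 12 tris(silyl ether) 7-bromo-2-{5-bromo-2,4-bis[(tert-butyldimethylsilyl)oxy]phenyl}-6-[(tert-butyldimethylsilyl)oxy]-1-benzofuran-3-carbaldehyde
Conditions: TBSCl (3.6 equiv), imidazole, DMF, 20 °C
Reagents that add atoms: tert-butyldimethylsilyl chloride, CC(C)(C)[Si](C)(C)Cl
Why: Imidazole-promoted O-silylation of phenols: all three hydroxyls are acidic and reachable, the aldehyde is a vinylogous ester (O1–C2=C3–CHO) and stays inert, and silyl ethers are chosen because fluoride can remove them later without acid.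

**Step 6**
Reactants: 13 prenyl bromide (1-bromo-3-methylbut-2-ene)
Product: 14 prenylstannane tributyl(3-methylbut-2-en-1-yl)stannane
Conditions: Bu3SnH, LiN(i-Pr)2, THF, 0 °C; then 13, −78 → 20 °C
Reagents that add atoms: tributylstannane, CCCC[SnH](CCCC)CCCC
Why: SN2 alkylation of a stannyl anion: the soft and bulky Bu3SnLi attacks the primary carbon of the allylic bromide, so the linear allylic stannane should form.

**Step 7**
Reactants: 12 tris(silyl ether) 7-bromo-2-{5-bromo-2,4-bis[(tert-butyldimethylsilyl)oxy]phenyl}-6-[(tert-butyldimethylsilyl)oxy]-1-benzofuran-3-carbaldehyde; 14 prenylstannane tributyl(3-methylbut-2-en-1-yl)stannane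
Product: 15 diprenyl tris(silyl ether) 2-{2,4-bis[(tert-butyldimethylsilyl)oxy]-5-(3-methylbut-2-en-1-yl)phenyl}-6-[(tert-butyldimethylsilyl)oxy]-7-(3-methylbut-2-en-1-yl)-1-benzofuran-3-carbaldehyde
Conditions: 14 (3 equiv), Pd(PPh3)4 (10 mol %), toluene, 110 °C
Reagents that add atoms: none
Why: Twofold Stille (Migita–Kosugi–Stille) coupling: zerovalent palladium inserts into each C–Br bond, the allylic stannane transfers its prenyl group quickly without fluoride or base, and reductive elimination from the aryl(allyl)palladium species takes place at the unsubstituted allyl terminus, so that linear prenyl groups form and the silyl ethers and the weakly electrophilic aldehyde are spared.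

**Step 8**
Reactants: 15 diprenyl tris(silyl ether) 2-{2,4-bis[(tert-butyldimethylsilyl)oxy]-5-(3-methylbut-2-en-1-yl)phenyl}-6-[(tert-butyldimethylsilyl)oxy]-7-(3-methylbut-2-en-1-yl)-1-benzofuran-3-carbaldehyde
Product: 16 eryvarin Q, 2-[2,4-dihydroxy-5-(3-methylbut-2-en-1-yl)phenyl]-6-hydroxy-7-(3-methylbut-2-en-1-yl)-1-benzofuran-3-carbaldehyde
Conditions: n-Bu4NF (3.3 equiv), AcOH (3.3 equiv), THF, 0 °C
Reagents that add atoms: none
Why: Fluoride-driven cleavage of aryl silyl ethers (strong Si–F bond): buffering with AcOH keeps the medium near neutral, so the aldehyde is untouched and the ortho-prenylphenols, which acid would close to chromans, are released intact.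

**Compound list**
1 | 2,4-dihydroxyacetophenone | CC(=O)c1ccc(O)cc1O | starting material
2 | 1-(5-bromo-2,4-dihydroxyphenyl)ethan-1-one | CC(=O)c1cc(Br)c(O)cc1O | intermediate
3 | 2-bromoresorcinol (2-bromobenzene-1,3-diol) | Oc1cccc(O)c1Br | starting material
4 | [(3-bromo-2,4-dihydroxyphenyl)methylidene]dimethylazanium chloride, formed in the flask | C[N+](C)=Cc1ccc(O)c(Br)c1O.[Cl-] | intermediate
5 | 3-bromo-2,4-dihydroxybenzaldehyde | O=Cc1ccc(O)c(Br)c1O | intermediate
6 | (E)-3-(3-bromo-2,4-dihydroxyphenyl)-1-(5-bromo-2,4-dihydroxyphenyl)prop-2-en-1-one, formed in the flask | O=C(/C=C/c1ccc(O)c(Br)c1O)c1cc(Br)c(O)cc1O | intermediate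
7 | 8-bromo-2-(5-bromo-2,4-dihydroxyphenyl)-7-hydroxychromenylium chloride | Oc1ccc2ccc(-c3cc(Br)c(O)cc3O)[o+]c2c1Br.[Cl-] | intermediate
8 | 8-bromo-2-(5-bromo-2,4-dihydroxyphenyl)-2-hydroperoxy-2H-chromen-7-ol (racemic), formed in the flask | OOC1(c2cc(Br)c(O)cc2O)C=Cc2ccc(O)c(Br)c2O1 | intermediate
9 | 2-bromo-3-hydroxy-6-(2-oxoethyl)phenyl 5-bromo-2,4-dihydroxybenzoate, formed in the flask | O=CCc1ccc(O)c(Br)c1OC(=O)c1cc(Br)c(O)cc1O | intermediate
10 | 7-bromo-2-(5-bromo-2,4-dihydroxyphenyl)-2,6-dihydroxy-2,3-dihydro-1-benzofuran-3-carbaldehyde (mixture of diastereomers), formed in the flask | O=CC1c2ccc(O)c(Br)c2OC1(O)c1cc(Br)c(O)cc1O | intermediate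
11 | 7-bromo-2-(5-bromo-2,4-dihydroxyphenyl)-6-hydroxy-1-benzofuran-3-carbaldehyde | O=Cc1c(-c2cc(Br)c(O)cc2O)oc2c(Br)c(O)ccc12 | intermediate
12 | 7-bromo-2-{5-bromo-2,4-bis[(tert-butyldimethylsilyl)oxy]phenyl}-6-[(tert-butyldimethylsilyl)oxy]-1-benzofuran-3-carbaldehyde | O=Cc1c(-c2cc(Br)c(O[Si](C)(C)C(C)(C)C)cc2O[Si](C)(C)C(C)(C)C)oc2c(Br)c(O[Si](C)(C)C(C)(C)C)ccc12 | intermediate
13 | prenyl bromide (1-bromo-3-methylbut-2-ene) | CC(C)=CCBr | starting material
14 | tributyl(3-methylbut-2-en-1-yl)stannane | CCCC[Sn](CCCC)(CCCC)CC=C(C)C | intermediate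
15 | 2-{2,4-bis[(tert-butyldimethylsilyl)oxy]-5-(3-methylbut-2-en-1-yl)phenyl}-6-[(tert-butyldimethylsilyl)oxy]-7-(3-methylbut-2-en-1-yl)-1-benzofuran-3-carbaldehyde | CC(C)=CCc1cc(-c2oc3c(CC=C(C)C)c(O[Si](C)(C)C(C)(C)C)ccc3c2C=O)c(O[Si](C)(C)C(C)(C)C)cc1O[Si](C)(C)C(C)(C)C | intermediate
16 | eryvarin Q | CC(C)=CCc1cc(-c2oc3c(CC=C(C)C)c(O)ccc3c2C=O)c(O)cc1O | target

**Step count**
Total step count: 8.
Longest linear sequence: 6 (step 1 or 2, then steps 3, 4, 5, 7 and 8).

**Steps most likely to fail**

**Step 4 (peroxide ring contraction).**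
- Ring B may migrate in place of C3.
- The aryl ester may hydrolyse before the C–C bond closes.
- The hemiketal may open to its keto aldehyde form, and the free 2'-hydroxyl may then capture the formyl carbon, which drifts toward a chromone ring.
- Peroxide may attack the product aldehyde further.

The fallback sets out from 2 and 5 and comes back at 11. It moves an aryl group instead of contracting a ring. Ketone 2 is benzylated (BnBr, K2CO3, DMF) to the dibenzyl ketone F1. Aldehyde 5 is protected (MOMCl, NaH, DMF) as the bis(methoxymethyl) aldehyde F2. A base-mediated Claisen–Schmidt condensation (KOH, EtOH) joins them to the protected (E)-chalcone F3. The trivalent iodine reagent PhI(OH)OTs in MeOH–HC(OMe)3 brings about the known oxidative 1,2-aryl shift of chalcones and gives the racemic alpha-aryl beta-keto acetal F4. p-TsOH in (CF3)2CHOH removes both methoxymethyl groups and the acetal, the freed ortho-hydroxyl adds to the ketone, and water is lost to give the ring B dibenzyl formylbenzofuran F5. The benzyl ethers keep the 2'-oxygen from closing a chromone. BCl3 with pentamethylbenzene (CH2Cl2, −78 °C) then frees 11.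

**Step 7 (twofold prenyl Stille coupling).**
- Oxidative addition at the C7–Br bond, flanked by O1 and the 6-silyloxy group, may stall after the first coupling.
- Part of the prenyl transfer may go through the substituted allyl terminus.
- A palladium hydride may move the double bond into conjugation.
- An allyl group may be transferred to the aldehyde.

The fallback sets out from 12 and comes back at 15. A twofold Stille coupling with the smaller allyltributylstannane, which raises no regiochemical question (Pd(PPh3)4, toluene, 110 °C), gives the 7,5'-diallyl tris(silyl ether) F6. Cross metathesis with excess 2-methylbut-2-ene (second-generation Grubbs catalyst, CH2Cl2, 40 °C) turns both allyl groups into prenyl groups and delivers 15.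

**Step 3 (acid condensation to the flavylium salt).**
- The aldol between two hydrogen-bonded, bromine-deactivated partners may be slow.
- Long exposure to acid may cause loss or migration of bromine by ipso-protonation.
- The chalcone may drain away by conjugate addition of the 2'-hydroxyl.

The fallback sets out from 2 and 5 and comes back at 7. The C–C bond is made under base on partly protected partners, and acid is used only briefly for ring closure. Selective protection of the non-chelated 4-hydroxyls (MOMCl, K2CO3, acetone) gives the mono(methoxymethyl) ketone F7 and the mono(methoxymethyl) aldehyde F8. KOH in EtOH–H2O condenses them to the 2,2'-dihydroxychalcone bis(methoxymethyl) ether F9. A short treatment with HCl in AcOH–MeOH at 20 °C strips both methoxymethyl groups and closes the pyrylium ring to 7.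

**Further compounds**
F1 | step 4 | 1-[2,4-bis(benzyloxy)-5-bromophenyl]ethan-1-one | CC(=O)c1cc(Br)c(OCc2ccccc2)cc1OCc1ccccc1
F2 | step 4 | 3-bromo-2,4-bis(methoxymethoxy)benzaldehyde | O=Cc1ccc(OCOC)c(Br)c1OCOC
F3 | step 4 | (E)-1-[2,4-bis(benzyloxy)-5-bromophenyl]-3-[3-bromo-2,4-bis(methoxymethoxy)phenyl]prop-2-en-1-one | O=C(/C=C/c1ccc(OCOC)c(Br)c1OCOC)c1cc(Br)c(OCc2ccccc2)cc1OCc1ccccc1
F4 | step 4 | 1-[2,4-bis(benzyloxy)-5-bromophenyl]-2-[3-bromo-2,4-bis(methoxymethoxy)phenyl]-3,3-dimethoxypropan-1-one (racemic) | COC(OC)C(C(=O)c1cc(Br)c(OCc2ccccc2)cc1OCc1ccccc1)c1ccc(OCOC)c(Br)c1OCOC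
F5 | step 4 | 2-[2,4-bis(benzyloxy)-5-bromophenyl]-7-bromo-6-hydroxy-1-benzofuran-3-carbaldehyde | O=Cc1c(-c2cc(Br)c(OCc3ccccc3)cc2OCc2ccccc2)oc2c(Br)c(O)ccc12
F6 | step 7 | 7-allyl-2-{5-allyl-2,4-bis[(tert-butyldimethylsilyl)oxy]phenyl}-6-[(tert-butyldimethylsilyl)oxy]-1-benzofuran-3-carbaldehyde | C=CCc1cc(-c2oc3c(CC=C)c(O[Si](C)(C)C(C)(C)C)ccc3c2C=O)c(O[Si](C)(C)C(C)(C)C)cc1O[Si](C)(C)C(C)(C)C
F7 | step 3 | 1-[5-bromo-2-hydroxy-4-(methoxymethoxy)phenyl]ethan-1-one | CC(=O)c1cc(Br)c(OCOC)cc1O
F8 | step 3 | 3-bromo-2-hydroxy-4-(methoxymethoxy)benzaldehyde | O=Cc1ccc(OCOC)c(Br)c1O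
F9 | step 3 | (E)-3-[3-bromo-2-hydroxy-4-(methoxymethoxy)phenyl]-1-[5-bromo-2-hydroxy-4-(methoxymethoxy)phenyl]prop-2-en-1-one | O=C(/C=C/c1ccc(OCOC)c(Br)c1O)c1cc(Br)c(OCOC)cc1O
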